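The constants set how long the catalyst needs per turn of its cycle, and the next run hangs on that: dosed, charged at once, or through the tank.

    coupling partner + free catalyst → catalyst intermediate A (k1 = 4.3 /M/min)
    catalyst intermediate A ⇌ released group + catalyst intermediate B (K2 = 0.48 M, k2 = 0.63 /min)
    substrate + catalyst intermediate B → catalyst intermediate C (k3 = 7.6 /M/min)
    catalyst intermediate C ⇌ free catalyst + target (K4 = 11 M, k4 = 5.2 /min)
    coupling partner + free catalyst + target → free catalyst + over-reaction product (k5 = 2.2 /M²/min)
    coupling partner + protic impurity → quenched reagent (k6 = 0.66 /M/min)

| setting | winter | summer | dawn | midnight |
|---|---|---|---|---|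
| substrate | 0.50 M (fed, over 10.0 min) | 0.50 M | 0.50 M | 0.50 M |
| coupling partner | 0.900 M | 0.900 M (fed, over 10.0 min) | 0.900 M | 0.900 M |
| protic impurity | 0.0500 M | 0.0500 M | 0.0500 M | 0.0500 M |
| free catalyst | 75 mM | 75 mM | 75 mM | 75 mM |
| time | 20 min | 20 min | 20 min |  |
| remark | a stirred flask in which substrate is dosed at a steady rate over 10.0 min without added volume, worked up at 20 min | all but coupling partner at the start; coupling partner goes in evenly over 10.0 min, the run ends at 20 min | a closed flask charged with all of it at once and left for 20 min | one stirred flow tank at steady state, fed with the mixture as stated, mean residence time 20 min |

- the stated concentrations are those of everything mixed, before any reaction; amounts are the same in each set-up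
- the feed brings no volume worth counting
- run time (winter): 20 min

- the set-up with the highest amount of target at the outlet or at the end, in percent of the substrate put in ("none" if the first two lie within 2 percentage points) (winter / summer / dawn / midnight / none)
- amount of target at the outlet or at the end, in percent of the substrate put in, winter
- amount of target at the outlet or at the end, in percent of the substrate put in, summer
- amount of target at the outlet or at the end, in percent of the substrate put in, dawn
- amount of target at the outlet or at the end, in percent of the substrate put in, midnight

In quasi-steady state each catalyst form stands in proportion to its wait, so turnover runs at the catalyst charge 75 mM divided by the cycle time T, the sum of the waits. With b coupling partner, s substrate and w released group, in M: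

T = Tf + 14.0 M·s/b + (1 + w/0.48 M)·7.89 M·s/s

Here Tf = 1.78 min is the fixed part of the cycle time, the wait for release of the group and of the target. The term in w counts the return of catalyst intermediate B to its resting state, catalyst intermediate A.

The coupling step and the over-reaction both run on coupling partner times free catalyst, so over-reaction per turn is target times the selectivity factor g = 0.512 /M. A feed lowers s or b and so lengthens T, but g contains neither, so dosing costs turnover and buys no selectivity. As a simplification, the reckoning takes the whole charge of protic impurity off the coupling partner at the outset and puts b at 0.850 M, although at the start of dawn step 1 uses coupling partner 9.8 times as fast as step 6 does. It also lets b and s fall by N, the turnovers so far, and sets w equal to N, leaving aside the coupling partner that goes to over-reaction product or stays bound on the catalyst.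

For midnight, N = 75 mM × 20 min / T at the outlet composition. Starting from N = 0.350 M:

T = 3.76 min, so N = 0.399 M

T = 4.67 min, so N = 0.321 M

The two rounds bracket N, and their mean is 0.360 M. A tank gives target N/(1 + gN), which is 60.8% of the substrate.

For dawn, integrating dN = 75 mM dt / T up to 20 min gives the leftover substrate as an exponential with N in its exponent, so N goes round as well. Starting from N = 0.50 M:

N = 0.433 M

N = 0.461 M

A batch gives target (1 − exp(−gN))/g, which is 82.1% of the substrate. The next run is therefore charged at once, as dawn.

The forecast gives 75%, 74.5%, 76% and 61.5% for winter, summer, dawn and midnight and answers none, holding that “dosing either reagent changes little”.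

The simulation gives winter 74.7%, summer 72.7%, dawn 78.4% and midnight 58.2%, and the best is dawn; dawn stands lower than the reckoning.

At 20.0 min in dawn, the simulated concentrations give T = 6.89 min, and the substrate-side wait of 4.34 min is longer than Tf, while the wait at catalyst intermediate B alone is 32.0% of T against a reading of 30.8% of the catalyst. In the dawn flask charged with 0.30 M of substrate, T comes to 38.3 min, that share to 55.4%, and catalyst intermediate B stands at 54.3%.

(Its constants are those of an exercise; the flask was simulated.)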